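**Plan**
1. Retrosynthesis: cut C4′–Br first (H–Br across a C4′=C5′ alkene), then C3′–Cl (back to an allylic alcohol and an enone). Then cut oxane O1–C2 and C3–Br together (bromoetherification of a tertiary alcohol onto a prenyl alkene).
2. The carbocycle is cut at both ends of its only unsubstituted edge, C5′H2–C6′H2. Bonds C6′–C1′ and C5′–C4′ form in one [4+2] step between a 2-silyloxydiene (C1′=C2′–C3′=C4′) and a two-carbon unit at the acetylene oxidation level.
3. Enabling feature: oxane O1 sits on quaternary C6, which is bonded to ring carbon C1′, so O1 lies three bonds from C6′. An O–SiMe2 link from this oxygen to the C2 unit closes a temporary five-membered 1,2-oxasilole, so an unactivated ethyne reacts intramolecularly with a single regiochemistry.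
4. Forward order: geraniol (C10) and propanal (C3) give the acyclic chain. Carbocycle and oxasilole form together in step 9. Fluoride removes both silicon groups and leaves a carvone-type enone, the oxane closes next, and the ring chlorine and bromine come last.
5. Stereochemistry: C6 comes from a Sharpless epoxidation, C1′ from C6 through the tether, and C3 from C6 through a chair transition state. C3′ comes from C1′ (Luche reduction, then inversion) and C4′ from C3′ (bromine transfer anti to the axial chlorine).

Key step: step 9

Locants in the text are those of the target. Oxane: O1, C2 (CMe2), C3 (CHBr), C4, C5, C6 (C–CH3). Carbocycle: C1′ (CH on C6), C2′, C3′ (CHCl), C4′ (CBrCH3), C5′, C6′.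

**Step 1**
Reactants: 1 geraniol
Product: 2 (2S,3S)-2,3-epoxygeraniol
Conditions: Ti(OiPr)4 (cat.), L-(+)-diethyl tartrate (cat.), t-BuOOH, 4 Å MS, CH2Cl2, −20 °C
Reagents that add atoms: tert-butyl hydroperoxide, CC(C)(C)OO
Why: Sharpless asymmetric epoxidation: the titanium tartrate complex binds the allylic hydroxyl, so only the 2,3-alkene reacts, and L-(+)-tartrate directs oxygen to the face that gives the (2S,3S)-epoxide, whose C3 becomes C6 (S) of the target.

**Step 2**
Reactants: 2 (2S,3S)-2,3-epoxygeraniol
Product: 3 (2R,3S)-2-(chloromethyl)-3-methyl-3-(4-methylpent-3-en-1-yl)oxirane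
Conditions: PPh3, CCl4, NaHCO3, reflux
Reagents that add atoms: carbon tetrachloride, ClC(Cl)(Cl)Cl
Why: Appel reaction: chloride displaces the primary oxyphosphonium salt under buffered, nearly neutral conditions, so the acid-sensitive epoxide and its two stereocentres are untouched.

**Step 3**
Reactants: 3 (2R,3S)-2-(chloromethyl)-3-methyl-3-(4-methylpent-3-en-1-yl)oxirane; 4 propanal
Product: 6 (6S)-6,10-dimethylundec-9-en-4-yne-3,6-diol (both C3 epimers), via dilithiated (3S)-dehydrolinalool 5 (not isolated)
Conditions: n-BuLi (3.3 equiv), THF, −78 to −30 °C; then 4, −78 °C; aq NH4Cl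
Reagents that add atoms: none
Why: Base-induced eliminative opening of a 2,3-epoxy chloride (deprotonation at CH2Cl, epoxide opening, loss of HCl) keeps the C–O bond at the quaternary centre and gives the acetylide, which adds to the aldehyde (alkynylation); the new secondary carbinol centre forms without control and is removed in step 5.

**Step 4**
Reactants: 6 (6S)-6,10-dimethylundec-9-en-4-yne-3,6-diol
Product: 7 (4E,6S)-6,10-dimethylundeca-4,9-diene-3,6-diol (both C3 epimers)
Conditions: NaAlH2(OCH2CH2OMe)2 (Red-Al), THF, 0 °C to rt; aq Rochelle salt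
Reagents that add atoms: none
Why: Hydroxyl-directed trans-hydroalumination of the propargylic alkyne followed by protonolysis gives only the E-alkene, and the isolated trisubstituted alkene is inert to the aluminium hydride.

**Step 5**
Reactants: 7 (4E,6S)-6,10-dimethylundeca-4,9-diene-3,6-diol
Product: 8 (4E,6S)-6-hydroxy-6,10-dimethylundeca-4,9-dien-3-one
Conditions: MnO2 (activated, excess), CH2Cl2, rt
Reagents that add atoms: none
Why: Allylic oxidation with MnO2 is chemoselective because only the secondary allylic alcohol carries a carbinol hydrogen, and the E-alkene and the tertiary centre are unaffected.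

**Step 6**
Reactants: 9 dichlorodimethylsilane; 10 ethynylmagnesium bromide
Product: 11 chloro(ethynyl)dimethylsilane
Conditions: 9 (3 equiv), THF, −78 °C to rt; filtration, fractional distillation
Reagents that add atoms: none
Why: Nucleophilic substitution at silicon by the Grignard reagent, where the excess of 9 should hold the reaction at monosubstitution.

**Step 7**
Reactants: 8 (4E,6S)-6-hydroxy-6,10-dimethylundeca-4,9-dien-3-one; 11 chloro(ethynyl)dimethylsilane
Product: 12 (4E,6S)-6-{[ethynyl(dimethyl)silyl]oxy}-6,10-dimethylundeca-4,9-dien-3-one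
Conditions: imidazole, DMF, 0 °C to rt
Reagents that add atoms: none
Why: Imidazole-promoted silyl ether formation: the small dimethylsilyl chloride reaches the hindered tertiary alcohol, and the mild base leaves the enone and the Si–C(sp) bond intact.

**Step 8**
Reactants: 12 (4E,6S)-6-{[ethynyl(dimethyl)silyl]oxy}-6,10-dimethylundeca-4,9-dien-3-one
Product: 13 (2Z,4E,6S)-3-[(tert-butyldimethylsilyl)oxy]-6-{[ethynyl(dimethyl)silyl]oxy}-6,10-dimethylundeca-2,4,9-triene
Conditions: TBSOTf, Et3N, CH2Cl2, −78 to 0 °C; Et3N-deactivated silica
Reagents that add atoms: tert-butyldimethylsilyl trifluoromethanesulfonate, CC(C)(C)[Si](C)(C)OS(=O)(=O)C(F)(F)F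
Why: Soft enolisation with silyl triflate and amine takes the only enolisable position (the ethyl CH2, as there is no γ-hydrogen) and should give the Z-enol ether, which places the terminal methyl group outside the s-cis diene.

**Step 9**
Reactants: 13 (2Z,4E,6S)-3-[(tert-butyldimethylsilyl)oxy]-6-{[ethynyl(dimethyl)silyl]oxy}-6,10-dimethylundeca-2,4,9-triene
Product: 14 (3S,3aS,6R)-5-[(tert-butyldimethylsilyl)oxy]-1,1,3,6-tetramethyl-3-(4-methylpent-3-en-1-yl)-1,3,3a,6-tetrahydro-2,1-benzoxasilole
Conditions: PhMe (0.01 M), BHT (cat.), base-washed sealed tube, argon, 150–160 °C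
Reagents that add atoms: none
Why: This is a thermal, concerted, suprafacial [4+2] cycloaddition (intramolecular Diels–Alder reaction, type 1) in which the electron-rich 2-silyloxydiene adds the ethynylsilane, the silicon-bearing alkyne carbon bonding to the diene terminus next to the carbinol carbon (future C6′–C1′ bond) and the terminal alkyne carbon to the methyl-bearing terminus (future C5′–C4′ bond). The closest known reaction types are the temporary-silicon-tethered Diels–Alder reactions of unsaturated silyl ethers of dienols, where the silane serves as a traceless C2 unit, and the thermal cycloadditions of 1,3-dien-8-ynes. Two rings close at once: the cyclohexa-1,4-diene by the cycloaddition itself and the five-membered 1,2-oxasilole in the fused mode imposed by the three-atom C–O–Si tether, the bridged mode being geometrically out of reach. The ring CH (C3a, future C1′) is controlled by the S carbinol centre, because the tether holds the C–O bond perpendicular to the diene over the reacting face and so leaves the site that nearly eclipses the C=C bond (allylic 1,3-strain against the vinylic H) to the methyl group and the open site beside the terminal H to the homoprenyl chain, which puts methyl cis to the ring CH= on the oxasilole; C6 of 14 follows from the diene geometry (both outside substituents end cis) and is erased in step 10. The step needs site selectivity for the alkyne over the equally tethered side-chain alkene, secured because that alkene would have to bond through its fully substituted carbon, and regioselectivity, secured by the tether, while the gem-disubstituted carbinol carbon (Thorpe–Ingold effect) should bring the unactivated alkyne into reach at this temperature. Since an alkyne has no endo or exo orientation, selection of the diene face is the only stereochemical variable, and its intrinsic bias (methyl against a primary alkyl chain) is expected to be modest.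

**Step 10**
Reactants: 14 (3S,3aS,6R)-5-[(tert-butyldimethylsilyl)oxy]-1,1,3,6-tetramethyl-3-(4-methylpent-3-en-1-yl)-1,3,3a,6-tetrahydro-2,1-benzoxasilole
Product: 16 (5S)-5-[(2S)-2-hydroxy-6-methylhept-5-en-2-yl]-2-methylcyclohex-2-en-1-one, via deconjugated cyclohex-3-enone 15 (not isolated)
Conditions: Bu4NF·3H2O (4 equiv), THF, 0 °C to rt, argon
Reagents that add atoms: none
Why: Fluoride-induced desilylation: the enol ether is unmasked to the ketone, dienolate formation places the C–Si bond in a vinylogous α-position so that protodesilylation is easy (giving 15), and the basic medium moves the alkene into conjugation, while the ring CH (future C1′) is never acidic and keeps its configuration.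

**Step 11**
Reactants: 16 (5S)-5-[(2S)-2-hydroxy-6-methylhept-5-en-2-yl]-2-methylcyclohex-2-en-1-one
Product: 17 (5S)-5-[(2S,5R)-5-bromo-2,6,6-trimethyloxan-2-yl]-2-methylcyclohex-2-en-1-one
Conditions: 2,4,4,6-tetrabromocyclohexa-2,5-dienone (TBCO), MeNO2, 0 °C, dark
Reagents that add atoms: 2,4,4,6-tetrabromocyclohexa-2,5-dienone, O=C1C(Br)=CC(Br)(Br)C=C1Br
Why: Bromoetherification (6-endo, Markovnikov opening of the bromonium ion at the dimethyl-substituted carbon): the electron-poor enone alkene does not compete, anti addition in a chair transition state forces bromine equatorial, and the axial site on target C6, which faces an axial methyl group on C2, takes the methyl rather than the cyclohexenonyl group, so target C3 is set as R from C6.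

**Step 12**
Reactants: 17 (5S)-5-[(2S,5R)-5-bromo-2,6,6-trimethyloxan-2-yl]-2-methylcyclohex-2-en-1-one
Product: 18 (1S,5S)-5-[(2S,5R)-5-bromo-2,6,6-trimethyloxan-2-yl]-2-methylcyclohex-2-en-1-ol
Conditions: NaBH4, CeCl3·7H2O, MeOH, −78 to −20 °C
Reagents that add atoms: none
Why: Luche reduction: the cerium-modified borohydride adds 1,2 and axially to the half-chair with the oxanyl group equatorial, which should give the pseudo-equatorial alcohol cis to that group (the cis-carveol pattern), so C3′ is set from C1′.

**Step 13**
Reactants: 18 (1S,5S)-5-[(2S,5R)-5-bromo-2,6,6-trimethyloxan-2-yl]-2-methylcyclohex-2-en-1-ol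
Product: 19 (3R,6S)-3-bromo-6-[(1S,5R)-5-chloro-4-methylcyclohex-3-en-1-yl]-2,2,6-trimethyloxane
Conditions: PPh3, Cl3CC(O)CCl3, CH2Cl2, 0 °C, short reaction time; used promptly
Reagents that add atoms: hexachloroacetone, ClC(Cl)(Cl)C(=O)C(Cl)(Cl)Cl
Why: Appel-type chlorination: direct SN2 displacement of the allylic oxyphosphonium ion inverts C3′ to the pseudo-axial chloride (R) trans to the oxanyl group, and the short time at low temperature is chosen to suppress SN2′ attack and ion-pair return.

**Step 14**
Reactants: 19 (3R,6S)-3-bromo-6-[(1S,5R)-5-chloro-4-methylcyclohex-3-en-1-yl]-2,2,6-trimethyloxane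
Product: 20 (3R,6S)-3-bromo-6-[(1S,3R,4R)-4-bromo-3-chloro-4-methylcyclohexyl]-2,2,6-trimethyloxane (target)
Conditions: Co(acac)2 (0.25 equiv), t-BuOOH (0.25 equiv), Et3SiH, TsBr, CH2Cl2/n-PrOH, rt, argon, dark
Reagents that add atoms: 4-methylbenzenesulfonyl bromide, Cc1ccc(cc1)S(=O)(=O)Br
Why: Markovnikov hydrobromination by metal-hydride hydrogen atom transfer (Mukaiyama-type hydrofunctionalisation): the cobalt hydride gives H to the less substituted C5′, the tertiary C4′ radical takes bromine from TsBr under neutral conditions that spare the acid-labile di-tertiary ether, and in the chair with the oxanyl group equatorial the axial C3′–Cl bond shields the lower face, so bromine enters axially and anti to give the trans-diaxial (3′R,4′R) pair.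

**Compound list**
1 | geraniol | CC(C)=CCC/C(C)=C/CO | starting material
2 | (2S,3S)-2,3-epoxygeraniol | CC(C)=CCC[C@]1(C)O[C@H]1CO | intermediate
3 | (2R,3S)-2-(chloromethyl)-3-methyl-3-(4-methylpent-3-en-1-yl)oxirane | CC(C)=CCC[C@]1(C)O[C@H]1CCl | intermediate
4 | propanal | CCC=O | starting material
5 | dilithium salt of (3S)-3,7-dimethyloct-6-en-1-yn-3-ol (not isolated) | CC(C)=CCC[C@](C)(O[Li])C#C[Li] | intermediate
6 | (6S)-6,10-dimethylundec-9-en-4-yne-3,6-diol, both C3 epimers | CC(C)=CCC[C@](C)(O)C#CC(O)CC | intermediate
7 | (4E,6S)-6,10-dimethylundeca-4,9-diene-3,6-diol, both C3 epimers | CC(C)=CCC[C@](C)(O)/C=C/C(O)CC | intermediate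
8 | (4E,6S)-6-hydroxy-6,10-dimethylundeca-4,9-dien-3-one | CC(C)=CCC[C@](C)(O)/C=C/C(=O)CC | intermediate
9 | dichlorodimethylsilane | C[Si](C)(Cl)Cl | starting material
10 | ethynylmagnesium bromide | C#C[Mg]Br | starting material
11 | chloro(ethynyl)dimethylsilane | C#C[Si](C)(C)Cl | intermediate
12 | (4E,6S)-6-{[ethynyl(dimethyl)silyl]oxy}-6,10-dimethylundeca-4,9-dien-3-one | CC(C)=CCC[C@](C)(O[Si](C)(C)C#C)/C=C/C(=O)CC | intermediate
13 | (2Z,4E,6S)-3-[(tert-butyldimethylsilyl)oxy]-6-{[ethynyl(dimethyl)silyl]oxy}-6,10-dimethylundeca-2,4,9-triene | CC(C)=CCC[C@](C)(O[Si](C)(C)C#C)/C=C/C(O[Si](C)(C)C(C)(C)C)=C/C | intermediate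
14 | (3S,3aS,6R)-5-[(tert-butyldimethylsilyl)oxy]-1,1,3,6-tetramethyl-3-(4-methylpent-3-en-1-yl)-1,3,3a,6-tetrahydro-2,1-benzoxasilole | CC(C)=CCC[C@]1(C)O[Si](C)(C)C2=C[C@@H](C)C(O[Si](C)(C)C(C)(C)C)=C[C@@H]12 | intermediate
15 | (5R)-5-[(2S)-2-hydroxy-6-methylhept-5-en-2-yl]-2-methylcyclohex-3-en-1-one, C2 epimers (not isolated) | CC(C)=CCC[C@](C)(O)[C@H]1C=CC(C)C(=O)C1 | intermediate
16 | (5S)-5-[(2S)-2-hydroxy-6-methylhept-5-en-2-yl]-2-methylcyclohex-2-en-1-one | CC(C)=CCC[C@](C)(O)[C@H]1CC=C(C)C(=O)C1 | intermediate
17 | (5S)-5-[(2S,5R)-5-bromo-2,6,6-trimethyloxan-2-yl]-2-methylcyclohex-2-en-1-one | CC1(C)O[C@](C)([C@H]2CC=C(C)C(=O)C2)CC[C@H]1Br | intermediate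
18 | (1S,5S)-5-[(2S,5R)-5-bromo-2,6,6-trimethyloxan-2-yl]-2-methylcyclohex-2-en-1-ol | CC1(C)O[C@](C)([C@H]2CC=C(C)[C@@H](O)C2)CC[C@H]1Br | intermediate
19 | (3R,6S)-3-bromo-6-[(1S,5R)-5-chloro-4-methylcyclohex-3-en-1-yl]-2,2,6-trimethyloxane | CC1(C)O[C@](C)([C@H]2CC=C(C)[C@H](Cl)C2)CC[C@H]1Br | intermediate
20 | (3R,6S)-3-bromo-6-[(1S,3R,4R)-4-bromo-3-chloro-4-methylcyclohexyl]-2,2,6-trimethyloxane | CC1(C)O[C@](C)([C@H]2CC[C@@](C)(Br)[C@H](Cl)C2)CC[C@H]1Br | target

**Step count and risks**

Total step count: 14. Longest linear sequence: 13 (steps 1–5 and 7–14).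

Steps most likely to fail:

**Step 9.** The methyl group and the homoprenyl chain on the carbinol carbon are discriminated only weakly, so facial selectivity may be poor. Long heating may also erode the silyl dienol ether or aromatise the cyclohexadiene. The unwanted C3a epimer would have to be removed by chromatography, most easily at 16.
Fallback: set out from 13 and replace the thermal pericyclic reaction by a metal-catalysed [4+2] that runs through a rhodacycle. The diene and alkyne undergo oxidative cyclisation on cationic monovalent rhodium, followed by reductive elimination. Conditions would be [Rh(cod)Cl]2, AgSbF6 and an enantiopure bisphosphine such as Me-DuPhos (both antipodes to be screened) in ClCH2CH2Cl at rt to 40 °C. The ligand, not the substituents on the carbinol carbon, then selects the diene face, and no heating is needed. The route is rejoined at 14, and no compound outside the list is made (F0).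

**Step 14.** A sulfonyl-radical chain addition (bromosulfonylation) may outrun hydrogen atom transfer. The β-chloroalkyl radical may lose its chlorine atom. Bromine transfer may occur on both faces.
Fallback: set out from 19 and make the C4′–Br bond by ionic substitution instead of atom transfer. Mukaiyama hydration (Mn(dpm)3, PhSiH3, O2, i-PrOH/CH2Cl2, 0 °C) gives the tertiary chlorohydrin F3, and either carbinol epimer serves. Activation of its free hydroxyl alone with 1-bromo-N,N,2-trimethylprop-1-en-1-amine (CH2Cl2, 0 °C to rt, neutral) then ionises C4′ with assistance from the anti chlorine. Bromide attacks axially, anti to chlorine, at the tertiary carbon. The route is rejoined at 20.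

**Step 11.** Closure in the 5-exo mode to the oxolane with an exocyclic CMe2Br group may compete with the 6-endo mode.
Fallback: set out from 16 and use divalent mercury, whose alkene complex opens more strictly in the Markovnikov sense. Hg(O2CCF3)2 in MeNO2 at 0 °C gives the oxanyl organomercury trifluoroacetate F1, and aqueous KBr converts it to the organomercury bromide F2. Bromodemercuration with Br2 in pyridine (0 °C, dark, retention) then places the equatorial bromine. The route is rejoined at 17.

**Further compounds**
F0 | step 9 | none | none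
F1 | step 11 | {(3R,6S)-2,2,6-trimethyl-6-[(1S)-4-methyl-5-oxocyclohex-3-en-1-yl]oxan-3-yl}mercury trifluoroacetate | CC1(C)O[C@](C)([C@H]2CC=C(C)C(=O)C2)CC[C@H]1[Hg]OC(=O)C(F)(F)F
F2 | step 11 | bromo{(3R,6S)-2,2,6-trimethyl-6-[(1S)-4-methyl-5-oxocyclohex-3-en-1-yl]oxan-3-yl}mercury | CC1(C)O[C@](C)([C@H]2CC=C(C)C(=O)C2)CC[C@H]1[Hg]Br
F3 | step 14 | (2R,4S)-4-[(2S,5R)-5-bromo-2,6,6-trimethyloxan-2-yl]-2-chloro-1-methylcyclohexan-1-ol, C1 epimers | CC1(C)O[C@](C)([C@H]2CCC(C)(O)[C@H](Cl)C2)CC[C@H]1Br
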